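(Readings and results are calculated on assumed constants.)

**Easy start.** The easy step is to balance what enters and leaves Q, the dissolved form of solid Z, in these flasks.

| flask | Z | G | remark | time |
|---|---|---|---|---|
| north-east | 36 mM | 0.13 mol% | run made earlier |  |
| north-west | 36 mM | 0.3 mol% | run made earlier |  |
| flask | 36 mM | 0.2 mol% |  | 10 min |

- north-east (time / min: E / %, Q / %, Z / %): 1.00: 0.2, 1.6, 97.7; 2.00: 0.4, 2.7, 97.1; 3.00: 0.8, 2.4, 96.8; 6.00: 3.5, 3.0, 92.8; 12.0: 8.5, 2.6, 87.7
- north-west (time / min: E / %, Q / %, Z / %): 1.00: 0.2, 1.0, 98.6; 3.00: 1.2, 2.6, 96.0; 6.00: 4.0, 2.6, 92.5; 8.00: 4.9, 2.7, 91.6; 12.0: 8.5, 3.1, 87.3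

(readings scatter by 0.3 percentage points)

- solid, in amounts per volume of the solution: Z
- at the start none of Z is in solution
- Q is what Z becomes in solution
- Q means what is dissolved; the solid is not counted in it

- E at 10 min, in percent of the Z charged
- concentration of Q in solution at 10 min, in percent of saturation

**Two rates.** I assume that solid Z feeds Q in proportion to the gap below saturation, [Q]s − [Q], and that a first-order drain with constant c removes Q. [Q] then climbs with a rate constant r, the sum of feed and drain constants, to a plateau (a quasi-steady state). That plateau is a fraction of [Q]s equal to one minus c/r.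

**The readings.** In both runs the plateau reads 2.83%. Dividing the mean fall of Z between 6.00 min and 12.0 min by it gives c = 0.304 min⁻¹. The mean Q at 1.00 min gives r = 0.617 min⁻¹, a rough reading given the scatter. So c reads half of r, and the saturation share, one minus c/r, reads 50.7%. This puts my estimate of [Q]s at 2.01 mM.

**Product E.** The north-east and north-west runs read E at 8.5% and 8.5% at 12.0 min, so I keep one line for the new flask. Its mean slope of 0.00792 min⁻¹ (as a fraction of the charge) gives 6.92% at 10 min.

**The forecast** gives E 6.8% (6.1% to 7.5%) and 95% of saturation (78% to 100%), holding that “the solution sits near saturation”; my share differs there.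

**The flask** gives E 6.82% and 51.4% of saturation, against my 6.92% and 50.7%.

    Q → L (k = 0.320 min⁻¹)
    G + L → G + E (k = 53000 M⁻¹ min⁻¹)
    Z ⇌ Q, rate k3*(cs3 - [Q]) while solid is left; crystals form when [Q] > cs3 (solubility = 2.00 mM, k = 0.340 min⁻¹)
    L → X (k = 0.410 min⁻¹)

**Not at rest.** In this flask Q stands at 2.86% at 10.0 min and 2.86% at 100 min, so its plateau holds over that time. The flask itself keeps moving: over that time E climbs from 6.82% to 81.2%, X from 0.733% to 8.73%, and Z falls from 89.4% to 6.94%.

**Second flask.** In a neighbour flask with 140 mM of Z and the same loading of G, at 10.0 min, keeping 50.7% and 2.01 mM gives Q as 0.728% of that charge. The computed flask holds 0.735%, with E at 1.93%.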